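Time is what you hold fixed first: compare two flasks at the same early times, and the ratio of their Q stands for the ratio of their rates.

| setting | Monday's | Friday's | Saturday's | Thursday's | Wednesday's |
|---|---|---|---|---|---|
| E | 50.0 mM | 20.0 mM | 75.0 mM | 50.0 mM | 17.0 mM |
| G | 125 mM | 95.0 mM | 125 mM | 250 mM | 380 mM |
| time |  |  |  |  | 35 min |

| run | time / min | [Q] / mM |
|---|---|---|
| Monday's run | 2.0 | 1.7 |
| Monday's run | 6.0 | 5.6 |
| Monday's run | 12 | 10.2 |
| Monday's run | 18 | 14.8 |
| Monday's run | 26 | 16.0 |
| Monday's run | 35 | 17.2 |
| Friday's run | 2.0 | 1.0 |
| Friday's run | 6.0 | 2.3 |
| Friday's run | 12 | 4.0 |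
| Friday's run | 18 | 5.8 |
| Friday's run | 26 | 8.8 |
| Friday's run | 35 | 8.4 |
| Saturday's run | 2.0 | 2.2 |
| Saturday's run | 6.0 | 9.0 |
| Saturday's run | 12 | 13.2 |
| Saturday's run | 18 | 16.4 |
| Saturday's run | 26 | 20.2 |
| Saturday's run | 35 | 22.0 |
| Thursday's run | 2.0 | 4.4 |
| Thursday's run | 6.0 | 8.7 |
| Thursday's run | 12 | 14.1 |
| Thursday's run | 18 | 16.8 |
| Thursday's run | 26 | 17.9 |
| Thursday's run | 35 | 17.3 |

(readings scatter by 0.5 mM)

- how the opening rate goes with [G] round the charge of the Monday's run: the exponent of the rate at two percent of E gone to Q
- how the opening rate goes with [E] round the charge of the Monday's run: the exponent of the rate at two percent of E gone to Q (one fixed amount of Q, the same in the runs compared)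
- Q in the Wednesday's run at 35 min, as a share of the E charged

- Overall: E + G -> Q.
- Constant volume, constant temperature.
- Readings of a species count what is bound in complexes too.
- "The second partner" is G.
- An order is taken over about fifteen percent of the charge, up and down.

Take Monday's and Thursday's runs. Both start with E at 50.0 mM, while G goes from 125 mM to 250 mM. Work in powers of ten, because an order is a slope on logarithms. The G charge rises by 0.301 in log10.

Two extreme versions of the flask can be solved in your head. In the first, G acts as charged, so the rate goes with G to the power one, and log10 of the rate rises by that same 0.301. In the second, G sits mostly in inactive pairs. The free part then goes as the square root of the charge, so the order is 0.5 and the rise is 0.150.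

Single readings are scattered, so add each run's readings up to 12 min. Monday's run gives 17.5 mM and Thursday's gives 27.2 mM, a rise of 0.192 in log10. Call the working order n, the apparent order in G: the log10 rise in early Q divided by the log10 rise in the G charge. Here the reading is n = 0.636, below one and above 0.5. So the real flask lies between the extremes, and G acts as if part of it were held back.

Now carry n to Wednesday's run. Its G charge stands a factor of 3.04 above Monday's, which is 0.483 in log10. Multiply by n to get 0.307, so G counts there for a factor of about 2.03. Commit to that order and that factor.

The forecast gave 1.05 for G, 0.75 for E and 46% for Wednesday's run, which it said “should reach its ceiling well before 35 min”.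

The flask gives 0.64 for G, 0.58 for E and 23.0% for Wednesday's run.

    E + G → Q (2.700 /M/min)
    Q + G → L (0.6480 /M/min)
    2 G ⇌ G2, settled at all times (13.80 /M)
    2 E ⇌ E2, settled at all times (284.0 /M)

Your n of 0.636 stands beside the flask's 0.64, and the pairing of G to G2 holds the order down: the same flask without that pairing gives an order of 1.0. At order one, Wednesday's G charge counts for a factor of 3.04; at n, it counts for 2.03, and in the scheme G both makes Q and turns Q into L. Because of the pairing, Wednesday's run holds 23.0% of its E charge as Q at 35 min, and the same run without it holds 0.0764%.

Readings and results were computed with made-up constants.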